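The quinone ring A (C1–C4, C4a, C8a; C2 carries the side chain) is cut into three pieces: C1 as the carbene carbon of an aryl(methoxy)carbene chromium complex built on the para-dioxygenated benzene ring B, C2–C3 as an alkyne already bearing the (R)-configured side chain, and C4 as a CO ligand. One Dötz benzannulation joins C1 to C2 and closes C4 onto C4a, the free ortho carbon of ring B, giving ring A as a hydroquinone monoether. The step exploits the 1,4-dioxygenation of ring A and the unsubstituted C4a–H of ring B; a removable boryl group on C3 steers the alkyne insertion. Oxidation, deprotection and esterification finish the target.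

Key step: step 8

Remark: ring atoms are numbered as in the target (C1, C4 quinone carbonyl carbons; C2 side-chain carbon; C3 quinone CH; C4a next to C4; C8a next to C1; C5, C8 hydroxylated). The boryl group is assumed to direct alkyne insertion as it does for simpler alkynyl pinacol boronates.

Step 1
Reactants: 1 4-methylpent-3-enoic acid
Product: 2 N-methoxy-N,4-dimethylpent-3-enamide
Conditions: MeNH(OMe)·HCl, EDC·HCl, N-methylmorpholine, CH2Cl2, 0 °C → rt
Reagents that add atoms: N,O-dimethylhydroxylamine hydrochloride, CNOC.Cl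
Why: Carbodiimide-mediated amide coupling should give the Weinreb amide without moving the β,γ-double bond, since no strong base is present.

Step 2
Reactants: 2 N-methoxy-N,4-dimethylpent-3-enamide; 3 lithium (trimethylsilyl)acetylide (commercial THF solution)
Product: 4 6-methyl-1-(trimethylsilyl)hept-5-en-1-yn-3-one
Conditions: THF, −78 → −20 °C; cold aq. NH4Cl
Reagents that add atoms: none
Why: Weinreb ketone synthesis: the chelated tetrahedral adduct should persist until the quench, so the acetylide adds once and the base-sensitive skipped ynone is released only on protonation.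

Step 3
Reactants: 4 6-methyl-1-(trimethylsilyl)hept-5-en-1-yn-3-one
Product: 5 (3R)-6-methyl-1-(trimethylsilyl)hept-5-en-1-yn-3-ol
Conditions: Ru[(1R,2R)-TsNCH(C6H5)CH(C6H5)NH](p-cymene) (0.5 mol %), i-PrOH, 25 °C
Reagents that add atoms: none
Why: Noyori asymmetric transfer hydrogenation of an ynone: the (R,R)-diamine catalyst should deliver hydride to the carbonyl face that gives the (R)-carbinol, the alkynyl group taking the place an aryl group takes in aryl ketone reductions, and the base-free amido complex should leave the skipped enone unisomerized.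

Step 4
Reactants: 5 (3R)-6-methyl-1-(trimethylsilyl)hept-5-en-1-yn-3-ol
Product: 6 tert-butyldimethyl{[(3R)-6-methyl-1-(trimethylsilyl)hept-5-en-1-yn-3-yl]oxy}silane
Conditions: TBSCl, imidazole, DMF, rt
Reagents that add atoms: tert-butyldimethylsilyl chloride, CC(C)(C)[Si](C)(C)Cl
Why: Standard silylation of a secondary alcohol; the TBS ether should withstand the organolithium, thermal and weakly acidic steps that follow.

Step 5
Reactants: 6 tert-butyldimethyl{[(3R)-6-methyl-1-(trimethylsilyl)hept-5-en-1-yn-3-yl]oxy}silane
Product: 9 tert-butyldimethyl{[(3R)-6-methyl-1-(4,4,5,5-tetramethyl-1,3,2-dioxaborolan-2-yl)hept-5-en-1-yn-3-yl]oxy}silane, via lithium acetylide 7 (not isolated), via lithium alkynylborate 8 (not isolated)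
Conditions: MeLi·LiBr, THF, 0 °C → rt; i-PrOBpin, −78 °C; HCl in Et2O, −78 °C → rt; filtered under argon, used crude
Reagents that add atoms: 2-isopropoxy-4,4,5,5-tetramethyl-1,3,2-dioxaborolane, CC(C)OB1OC(C)(C)C(C)(C)O1
Why: Methyllithium should attack the alkynyl silicon to release the lithium acetylide (desilylative lithiation), which is borylated by the isopropoxyborolane and freed from the ate complex by anhydrous HCl, the standard route to alkynyl pinacol boronates.

Step 6
Reactants: 10 hydroquinone
Product: 11 1,4-bis(methoxymethoxy)benzene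
Conditions: MOMCl, i-Pr2NEt, DMF, 0 °C → rt
Reagents that add atoms: chloromethyl methyl ether, COCCl
Why: Double MOM ether formation gives acetal ethers that direct ortho-lithiation and are later removed by mild acid.

Step 7
Reactants: 11 1,4-bis(methoxymethoxy)benzene; 12 chromium hexacarbonyl, Cr(CO)6
Product: 15 pentacarbonyl{[2,5-bis(methoxymethoxy)phenyl](methoxy)methylidene}chromium, (CO)5Cr=C(OMe)Ar, via aryllithium 13 (not isolated), via lithium acylchromate 14 (not isolated)
Conditions: n-BuLi, THF, 0 °C; Cr(CO)6, 0 °C → rt; MeOTf, CH2Cl2, 0 °C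
Reagents that add atoms: methyl trifluoromethanesulfonate, COS(=O)(=O)C(F)(F)F
Why: Directed ortho-metalation followed by the Fischer carbene synthesis: the aryllithium adds to a CO ligand of Cr(CO)6 and the acylchromate is O-methylated by the hard electrophile MeOTf.

Step 8
Reactants: 15 pentacarbonyl{[2,5-bis(methoxymethoxy)phenyl](methoxy)methylidene}chromium; 9 tert-butyldimethyl{[(3R)-6-methyl-1-(4,4,5,5-tetramethyl-1,3,2-dioxaborolan-2-yl)hept-5-en-1-yn-3-yl]oxy}silane
Product: 17 3-[(1R)-1-(tert-butyldimethylsilyloxy)-4-methylpent-3-en-1-yl]-4-methoxy-5,8-bis(methoxymethoxy)-2-(4,4,5,5-tetramethyl-1,3,2-dioxaborolan-2-yl)naphthalen-1-ol (target numbering: OMe on C1, side chain on C2, boron on C3, OH on C4), via arene chromium tricarbonyl complex 16 (not isolated)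
Conditions: THF, 50 °C, argon; then air, Et2O, daylight, rt
Reagents that add atoms: none
Why: Dötz benzannulation: loss of one CO from 15 lets alkyne 9 insert into the Cr=C bond so that the carbene carbon (future C1) bonds to the side-chain-bearing alkyne carbon (C2) and the boryl-bearing carbon (C3) becomes chromium-bound; CO insertion there gives a vinylketene whose ketene carbon (future C4) closes onto the only free ortho carbon of the arene (C4a), and tautomerization gives the naphthol as its Cr(CO)3 complex, which air demetalates. The closest precedent is the benzannulation of aryl(methoxy)carbene chromium complexes with alkynyl pinacol boronates, which places boron next to the CO-derived phenol carbon. Ring A is closed by a 6π electrocyclization of the aryl vinylketene (formal [3+2+1] assembly from carbene carbon, alkyne and CO). No stereocentre is created, and the propargylic stereocentre takes part in no bond change and should be carried through unchanged. The step needs regioselective insertion, secured by the electron-poor boryl group (the alkyl-substituted alkyne carbon is the more nucleophilic and attacks the carbene carbon), and chemoselectivity over the prenyl alkene, secured by its unactivated trisubstituted nature and the 1,5-enyne spacing that disfavours intramolecular cyclopropanation.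

Step 9
Reactants: 17 the naphthol boronate from step 8
Product: 18 3-[(1R)-1-(tert-butyldimethylsilyloxy)-4-methylpent-3-en-1-yl]-4-methoxy-5,8-bis(methoxymethoxy)naphthalen-1-ol
Conditions: AcOH, THF–H2O, 45 °C, argon
Reagents that add atoms: none
Why: Protodeboronation: the boron-bearing carbon is ortho to the free naphthol hydroxyl, so ipso-protonation through the keto tautomer and loss of boron to water should occur under conditions that leave the MOM and TBS ethers intact.

Step 10
Reactants: 18 the deborylated naphthol from step 9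
Product: 19 2-[(1R)-1-(tert-butyldimethylsilyloxy)-4-methylpent-3-en-1-yl]-5,8-bis(methoxymethoxy)naphthalene-1,4-dione
Conditions: PhI(OAc)2, MeCN–H2O, 0 °C
Reagents that add atoms: water, O
Why: Hypervalent iodine oxidation of a para-methoxynaphthol (oxidative demethylation): water adds to the methoxy-bearing carbon of the phenoxenium ion and methanol is lost, which should give the quinone while ring B, lacking a free hydroxyl, stays untouched.

Step 11
Reactants: 19 the protected quinone from step 10
Product: 20 shikonin, 5,8-dihydroxy-2-[(1R)-1-hydroxy-4-methylpent-3-en-1-yl]naphthalene-1,4-dione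
Conditions: 2 M aq. HCl, THF, 35 °C
Reagents that add atoms: none
Why: Acid hydrolysis should cleave both aryl MOM acetals, activated by the peri quinone carbonyls, and the silyl ether, while the carbinol on the electron-poor quinone does not ionize, so the stereocentre is retained.

Step 12
Reactants: 20 shikonin; 21 3-methylbutanoic acid (isovaleric acid)
Product: 22 isovalerylshikonin, (1R)-1-(5,8-dihydroxy-1,4-dioxo-1,4-dihydronaphthalen-2-yl)-4-methylpent-3-en-1-yl 3-methylbutanoate
Conditions: DCC, DMAP (cat.), CH2Cl2, 0 °C → rt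
Reagents that add atoms: none
Why: Steglich esterification: the secondary side-chain hydroxyl should be acylated selectively because the two peri phenols are chelated to the quinone carbonyls and poorly nucleophilic.

Compound list
1 | 4-methylpent-3-enoic acid | CC(C)=CCC(=O)O | starting material
2 | N-methoxy-N,4-dimethylpent-3-enamide | CC(C)=CCC(=O)N(C)OC | intermediate
3 | lithium (trimethylsilyl)acetylide | [Li]C#C[Si](C)(C)C | starting material
4 | 6-methyl-1-(trimethylsilyl)hept-5-en-1-yn-3-one | CC(C)=CCC(=O)C#C[Si](C)(C)C | intermediate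
5 | (3R)-6-methyl-1-(trimethylsilyl)hept-5-en-1-yn-3-ol | CC(C)=CC[C@@H](O)C#C[Si](C)(C)C | intermediate
6 | tert-butyldimethyl{[(3R)-6-methyl-1-(trimethylsilyl)hept-5-en-1-yn-3-yl]oxy}silane | CC(C)=CC[C@@H](O[Si](C)(C)C(C)(C)C)C#C[Si](C)(C)C | intermediate
7 | [(3R)-3-(tert-butyldimethylsilyloxy)-6-methylhept-5-en-1-yn-1-yl]lithium | CC(C)=CC[C@@H](O[Si](C)(C)C(C)(C)C)C#C[Li] | intermediate
8 | lithium [(3R)-3-(tert-butyldimethylsilyloxy)-6-methylhept-5-en-1-yn-1-yl](isopropoxy)(pinacolato)borate | [Li+].CC(C)=CC[C@@H](O[Si](C)(C)C(C)(C)C)C#C[B-]1(OC(C)C)OC(C)(C)C(C)(C)O1 | intermediate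
9 | tert-butyldimethyl{[(3R)-6-methyl-1-(4,4,5,5-tetramethyl-1,3,2-dioxaborolan-2-yl)hept-5-en-1-yn-3-yl]oxy}silane | CC(C)=CC[C@@H](O[Si](C)(C)C(C)(C)C)C#CB1OC(C)(C)C(C)(C)O1 | intermediate
10 | hydroquinone | Oc1ccc(O)cc1 | starting material
11 | 1,4-bis(methoxymethoxy)benzene | COCOc1ccc(OCOC)cc1 | intermediate
12 | chromium hexacarbonyl | [Cr].[C-]#[O+].[C-]#[O+].[C-]#[O+].[C-]#[O+].[C-]#[O+].[C-]#[O+] | starting material
13 | [2,5-bis(methoxymethoxy)phenyl]lithium | [Li]c1cc(OCOC)ccc1OCOC | intermediate
14 | lithium pentacarbonyl[2,5-bis(methoxymethoxy)benzoyl]chromate | [Li+].[O-]C(=[Cr])c1cc(OCOC)ccc1OCOC.[C-]#[O+].[C-]#[O+].[C-]#[O+].[C-]#[O+].[C-]#[O+] | intermediate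
15 | pentacarbonyl{[2,5-bis(methoxymethoxy)phenyl](methoxy)methylidene}chromium | COC(=[Cr])c1cc(OCOC)ccc1OCOC.[C-]#[O+].[C-]#[O+].[C-]#[O+].[C-]#[O+].[C-]#[O+] | intermediate
16 | tricarbonylchromium complex of naphthol 17 (chromium bound to ring A) | CC(C)=CC[C@@H](O[Si](C)(C)C(C)(C)C)c1c(OC)c2c(OCOC)ccc(OCOC)c2c(O)c1B3OC(C)(C)C(C)(C)O3.[Cr].[C-]#[O+].[C-]#[O+].[C-]#[O+] | intermediate
17 | 3-[(1R)-1-(tert-butyldimethylsilyloxy)-4-methylpent-3-en-1-yl]-4-methoxy-5,8-bis(methoxymethoxy)-2-(4,4,5,5-tetramethyl-1,3,2-dioxaborolan-2-yl)naphthalen-1-ol | CC(C)=CC[C@@H](O[Si](C)(C)C(C)(C)C)c1c(OC)c2c(OCOC)ccc(OCOC)c2c(O)c1B3OC(C)(C)C(C)(C)O3 | intermediate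
18 | 3-[(1R)-1-(tert-butyldimethylsilyloxy)-4-methylpent-3-en-1-yl]-4-methoxy-5,8-bis(methoxymethoxy)naphthalen-1-ol | CC(C)=CC[C@@H](O[Si](C)(C)C(C)(C)C)c1cc(O)c2c(OCOC)ccc(OCOC)c2c1OC | intermediate
19 | 2-[(1R)-1-(tert-butyldimethylsilyloxy)-4-methylpent-3-en-1-yl]-5,8-bis(methoxymethoxy)naphthalene-1,4-dione | CC(C)=CC[C@@H](O[Si](C)(C)C(C)(C)C)C1=CC(=O)c2c(OCOC)ccc(OCOC)c2C1=O | intermediate
20 | shikonin, 5,8-dihydroxy-2-[(1R)-1-hydroxy-4-methylpent-3-en-1-yl]naphthalene-1,4-dione | CC(C)=CC[C@@H](O)C1=CC(=O)c2c(O)ccc(O)c2C1=O | intermediate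
21 | 3-methylbutanoic acid | CC(C)CC(=O)O | starting material
22 | isovalerylshikonin | CC(C)=CC[C@@H](OC(=O)CC(C)C)C1=CC(=O)c2c(O)ccc(O)c2C1=O | target

Total step count: 12. Longest linear sequence: 10 steps (steps 1–5, then 8–12).

Steps most likely to fail

Step 8. The alkyne is internal and hindered at both ends, so insertion may lose regiocontrol or the vinylcarbene may be diverted into indene or cyclobutenone formation instead of CO insertion and ring closure. The fallback sets out from 6 and comes back at 19. The silyl alkyne 6 is desilylated with K2CO3 in MeOH to the terminal alkyne tert-butyldimethyl{[(3R)-6-methylhept-5-en-1-yn-3-yl]oxy}silane F1. F1 and carbene complex 15 then undergo the classical Dötz benzannulation (THF, 50 °C; air), in which a terminal alkyne inserts with its unsubstituted carbon at the carbene carbon. This gives the regioisomeric naphthol 2-[(1R)-1-(tert-butyldimethylsilyloxy)-4-methylpent-3-en-1-yl]-4-methoxy-5,8-bis(methoxymethoxy)naphthalen-1-ol F2. Oxidation of F2 with PhI(OAc)2 in aqueous MeCN gives the same quinone 19, so borylation and deborylation drop out.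

Step 9. Cleavage of the C–B bond may be too slow under conditions mild enough to spare the acetal and silyl ethers, and the electron-rich naphthol may oxidize in the meantime. The fallback sets out from 6 and 15 and comes back at 18, replacing boron by silicon as the directing group. The silyl alkyne 6 itself is heated with 15 (THF, 60 °C; air), the silyl-bearing carbon taking the position next to the CO-derived carbon. This gives 3-[(1R)-1-(tert-butyldimethylsilyloxy)-4-methylpent-3-en-1-yl]-4-methoxy-5,8-bis(methoxymethoxy)-2-(trimethylsilyl)naphthalen-1-ol F3. Ipso-protodesilylation of this activated arylsilane (TFA, CH2Cl2, −20 °C, short contact, NaHCO3 quench) then gives 18.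

Step 11. The freed carbinol may add to the prenyl double bond under acid, and the hindered silyl ether may cleave incompletely. The fallback sets out from 19 and comes back at the target 22 without passing through 20. HF·pyridine in THF at 0 °C removes only the silyl ether to give 2-[(1R)-1-hydroxy-4-methylpent-3-en-1-yl]-5,8-bis(methoxymethoxy)naphthalene-1,4-dione F4. Acylation with 3-methylbutanoyl chloride, pyridine and catalytic DMAP gives (1R)-1-[5,8-bis(methoxymethoxy)-1,4-dioxo-1,4-dihydronaphthalen-2-yl]-4-methylpent-3-en-1-yl 3-methylbutanoate F5. With the hydroxyl now blocked as the ester, brief treatment with TFA in CH2Cl2 at 0 °C removes the two MOM groups and gives 22.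

Further compounds
F1 | step 8 | tert-butyldimethyl{[(3R)-6-methylhept-5-en-1-yn-3-yl]oxy}silane | CC(C)=CC[C@@H](O[Si](C)(C)C(C)(C)C)C#C
F2 | step 8 | 2-[(1R)-1-(tert-butyldimethylsilyloxy)-4-methylpent-3-en-1-yl]-4-methoxy-5,8-bis(methoxymethoxy)naphthalen-1-ol | CC(C)=CC[C@@H](O[Si](C)(C)C(C)(C)C)c1cc(OC)c2c(OCOC)ccc(OCOC)c2c1O
F3 | step 9 | 3-[(1R)-1-(tert-butyldimethylsilyloxy)-4-methylpent-3-en-1-yl]-4-methoxy-5,8-bis(methoxymethoxy)-2-(trimethylsilyl)naphthalen-1-ol | CC(C)=CC[C@@H](O[Si](C)(C)C(C)(C)C)c1c(OC)c2c(OCOC)ccc(OCOC)c2c(O)c1[Si](C)(C)C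
F4 | step 11 | 2-[(1R)-1-hydroxy-4-methylpent-3-en-1-yl]-5,8-bis(methoxymethoxy)naphthalene-1,4-dione | CC(C)=CC[C@@H](O)C1=CC(=O)c2c(OCOC)ccc(OCOC)c2C1=O
F5 | step 11 | (1R)-1-[5,8-bis(methoxymethoxy)-1,4-dioxo-1,4-dihydronaphthalen-2-yl]-4-methylpent-3-en-1-yl 3-methylbutanoate | CC(C)=CC[C@@H](OC(=O)CC(C)C)C1=CC(=O)c2c(OCOC)ccc(OCOC)c2C1=O
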